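**Plan**

- Retrosynthetic cuts: first the O–CH3 bond of a ring B 2-methyl ether (the only protecting group); then ring A bonds C1–C2 and C5–C6; then the enol-ester O–acyl bond; finally the C–CO2H and C–Cl bonds of ring B, back to 3,5-dimethoxytoluene.
- Enabling feature: ring A carries CO2Me at C1, OH at C2, the depside oxygen at C4 and CH3 at C6. C2–C3–C4–C5 with O2 and O4 is therefore a 1,1,3-trioxygenated butadiene, C1/C6 with ester and methyl is methyl but-2-ynoate, and O4 can carry the ring B acyl group from the start as an enol ester.
- Forward, ring B: bought as an arene, chlorinated between its two oxygens by directed lithiation, formylated at one of its two equivalent free positions, and oxidised to the acid.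
- Forward, ring A: the acid is placed on the enol oxygen of methyl acetoacetate, and γ-deprotonation/silylation gives the diene. Ring A is the only ring formed, by [4+2] cycloaddition with methyl but-2-ynoate and loss of methanol. A chelation-controlled BCl3 demethylation next to the depside carbonyl ends the route.
- Stereochemistry: the target has no stereocentre and no stereogenic double bond, so only regiochemistry has to be controlled.

Key step: step 6

Remark: enol ester 9 is written as its E isomer and the ketene acetal of 10 and 11 with the silyloxy (lithiooxy) group cis to C3. These are the expected geometries, but neither survives into ring A and neither matters for the outcome.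

**Route**

Step 1
Reactants: 1 3,5-dimethoxytoluene
Product: 3 2-chloro-1,3-dimethoxy-5-methylbenzene, via aryllithium 2 (not isolated)
Conditions: n-BuLi, THF, 0 °C to rt; then C2Cl6, −78 °C to rt
Reagents that add atoms: hexachloroethane, ClC(Cl)(Cl)C(Cl)(Cl)Cl
Why: Directed ortho-metalation: the C2–H between the two methoxy groups is by far the most acidic ring position of orcinol dimethyl ether, and the aryllithium should take chlorine from hexachloroethane by halogen transfer, which fixes the chlorine between the two oxygens without regiochemical ambiguity.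

Step 2
Reactants: 3 2-chloro-1,3-dimethoxy-5-methylbenzene
Product: 5 3-chloro-2,4-dimethoxy-6-methylbenzaldehyde, via α-chlorobenzyl methyl ether 4 (not isolated)
Conditions: Cl2CHOMe, TiCl4, CH2Cl2, −10 to 0 °C; then H2O
Reagents that add atoms: dichloromethyl methyl ether, COC(Cl)Cl (formyl carbon); water, O (formyl oxygen on hydrolysis)
Why: Rieche formylation (Friedel–Crafts type): the two open positions of mirror-symmetric 3 are equivalent, each ortho to one methoxy group and para to the other, so a single aldehyde should form whichever site reacts, and the short low-temperature exposure should leave the ethers intact.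

Step 3
Reactants: 5 3-chloro-2,4-dimethoxy-6-methylbenzaldehyde
Product: 6 3-chloro-2,4-dimethoxy-6-methylbenzoic acid
Conditions: NaClO2, NaH2PO4, 2-methylbut-2-ene, t-BuOH/H2O, rt
Reagents that add atoms: sodium chlorite, [Na+].[O-]Cl=O
Why: Pinnick oxidation takes even di-ortho-substituted benzaldehydes to the acids, and 2-methylbut-2-ene consumes the hypochlorous acid that could otherwise chlorinate the electron-rich ring.

Step 4
Reactants: 6 3-chloro-2,4-dimethoxy-6-methylbenzoic acid; 7 methyl acetoacetate
Product: 9 methyl (2E)-3-[(3-chloro-2,4-dimethoxy-6-methylbenzoyl)oxy]but-2-enoate, via acid chloride 8 (not isolated)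
Conditions: (COCl)2, cat. DMF, CH2Cl2, 0 °C to rt, evaporate; then 7, Et3N, CH2Cl2, 0 °C to rt
Reagents that add atoms: none
Why: Acid chloride formation through the catalytic chloroiminium species, then O-acylation of the triethylammonium enolate of the β-keto ester: a non-chelated enolate and a sterically shielded aroyl chloride both favour attack through oxygen, so the enol ester should form, mainly as the E isomer with the methyl group cis to the ester.

Step 5
Reactants: 9 methyl (2E)-3-[(3-chloro-2,4-dimethoxy-6-methylbenzoyl)oxy]but-2-enoate
Product: 11 (3Z)-4-methoxy-4-[(trimethylsilyl)oxy]buta-1,3-dien-2-yl 3-chloro-2,4-dimethoxy-6-methylbenzoate, via lithium dienolate 10 (not isolated)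
Conditions: LiN(i-Pr)2, Me3SiCl (present from the start), THF, −78 °C; evaporate, hexane, filter under argon; used crude
Reagents that add atoms: chlorotrimethylsilane, C[Si](C)(C)Cl
Why: Vinylogous (γ) deprotonation of a β-oxygenated crotonate and O-silylation of the dienolate, the standard entry to 1-alkoxy-1-silyloxy-3-oxybutadienes: the γ-methyl cis to the ester is removed by the carbonyl-bound amide faster than the less acidic benzylic methyl of ring B, the silyl chloride already present traps the dienolate before acyl transfer can occur, and the di-ortho-substituted aroate carbonyl is shielded from the amide.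

Step 6
Reactants: 11 (3Z)-4-methoxy-4-[(trimethylsilyl)oxy]buta-1,3-dien-2-yl 3-chloro-2,4-dimethoxy-6-methylbenzoate; 12 methyl but-2-ynoate
Product: 15 methyl 4-[(3-chloro-2,4-dimethoxy-6-methylbenzoyl)oxy]-2-hydroxy-6-methylbenzoate, via cyclohexadiene cycloadduct 13 (not isolated), via aryl silyl ether 14 (not isolated)
Conditions: 12 (5 equiv), toluene, 110 °C, sealed tube; then 1 M HCl, THF, rt
Reagents that add atoms: none
Why: Normal-electron-demand Diels–Alder reaction, concerted but asynchronous, between the electron-rich ketene-acetal diene and the ynoate, of the type known for 1-alkoxy-1-silyloxy-3-oxybutadienes and alkynoates with aromatization by loss of alcohol. Ring A is closed intermolecularly as a six-membered carbocycle, both new bonds (C1–C2 and C5–C6 of ring A) arising in the one [4+2] event; cyclohexa-1,4-diene 13 then aromatizes by 1,4-elimination of methanol from its mixed ketal, at the latest on the acidic work-up, which also hydrolyses silyl ether 14 to the C2 phenol. No stereocentre survives, since the ketal carbon of 13 is the only one formed and it is lost on aromatization. The selectivity needed is regiochemical, and it is secured because the ketene-acetal oxygens and the enol-ester oxygen both raise the HOMO coefficient at the CH2 terminus, which therefore bonds to the electrophilic β-carbon of the ynoate; this places the methyl group at C6 and the ketene-acetal carbon next to the ester as C2. The hindered aryl ester, the aryl chloride and the methyl ethers are inert to neutral heating, so the depside oxygen enters ring A already acylated while the C2 oxygen emerges free.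

Step 7
Reactants: 15 methyl 4-[(3-chloro-2,4-dimethoxy-6-methylbenzoyl)oxy]-2-hydroxy-6-methylbenzoate
Product: 17 methyl 4-[(3-chloro-2-hydroxy-4-methoxy-6-methylbenzoyl)oxy]-2-hydroxy-6-methylbenzoate, via boron chelate 16 (not isolated)
Conditions: BCl3 (3 equiv), CH2Cl2, −78 to 0 °C; then H2O
Reagents that add atoms: none
Why: Chelation-controlled ether cleavage by BCl3, as in the ortho-selective demethylation of 2,4-dimethoxy-6-alkylbenzoates: boron bound to the depside carbonyl reaches only the adjacent 2-methoxy group of ring B, which is also twisted out of plane between chlorine and the carbonyl, so chloride should remove that methyl alone while the 4-methoxy group, the methyl ester and the aryl ester persist at low temperature and the ring A phenol is merely held as its boron chelate until work-up.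

**Compound list**

1 | 3,5-dimethoxytoluene (1,3-dimethoxy-5-methylbenzene) | COc1cc(C)cc(OC)c1 | starting material
2 | (2,6-dimethoxy-4-methylphenyl)lithium | [Li]c1c(OC)cc(C)cc1OC | intermediate
3 | 2-chloro-1,3-dimethoxy-5-methylbenzene | COc1cc(C)cc(OC)c1Cl | intermediate
4 | 2-chloro-4-[chloro(methoxy)methyl]-1,3-dimethoxy-5-methylbenzene (racemic) | COC(Cl)c1c(C)cc(OC)c(Cl)c1OC | intermediate
5 | 3-chloro-2,4-dimethoxy-6-methylbenzaldehyde | O=Cc1c(C)cc(OC)c(Cl)c1OC | intermediate
6 | 3-chloro-2,4-dimethoxy-6-methylbenzoic acid | OC(=O)c1c(C)cc(OC)c(Cl)c1OC | intermediate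
7 | methyl acetoacetate (methyl 3-oxobutanoate) | CC(=O)CC(=O)OC | starting material
8 | 3-chloro-2,4-dimethoxy-6-methylbenzoyl chloride | O=C(Cl)c1c(C)cc(OC)c(Cl)c1OC | intermediate
9 | methyl (2E)-3-[(3-chloro-2,4-dimethoxy-6-methylbenzoyl)oxy]but-2-enoate | C/C(=C\C(=O)OC)OC(=O)c1c(C)cc(OC)c(Cl)c1OC | intermediate
10 | lithium 3-[(3-chloro-2,4-dimethoxy-6-methylbenzoyl)oxy]-1-methoxybuta-1,3-dien-1-olate (O–Li cis to C3) | [Li]O/C(OC)=C\C(=C)OC(=O)c1c(C)cc(OC)c(Cl)c1OC | intermediate
11 | (3Z)-4-methoxy-4-[(trimethylsilyl)oxy]buta-1,3-dien-2-yl 3-chloro-2,4-dimethoxy-6-methylbenzoate | C=C(OC(=O)c1c(C)cc(OC)c(Cl)c1OC)/C=C(/OC)O[Si](C)(C)C | intermediate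
12 | methyl but-2-ynoate | CC#CC(=O)OC | starting material
13 | methyl 4-[(3-chloro-2,4-dimethoxy-6-methylbenzoyl)oxy]-6-methoxy-2-methyl-6-[(trimethylsilyl)oxy]cyclohexa-1,4-diene-1-carboxylate (racemic) | COC(=O)C1=C(C)CC(OC(=O)c2c(C)cc(OC)c(Cl)c2OC)=CC1(OC)O[Si](C)(C)C | intermediate
14 | methyl 4-[(3-chloro-2,4-dimethoxy-6-methylbenzoyl)oxy]-2-methyl-6-[(trimethylsilyl)oxy]benzoate | COC(=O)c1c(C)cc(OC(=O)c2c(C)cc(OC)c(Cl)c2OC)cc1O[Si](C)(C)C | intermediate
15 | methyl 4-[(3-chloro-2,4-dimethoxy-6-methylbenzoyl)oxy]-2-hydroxy-6-methylbenzoate | COC(=O)c1c(C)cc(OC(=O)c2c(C)cc(OC)c(Cl)c2OC)cc1O | intermediate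
16 | methyl 4-({3-chloro-2-[(dichloroboranyl)oxy]-4-methoxy-6-methylbenzoyl}oxy)-2-[(dichloroboranyl)oxy]-6-methylbenzoate | COC(=O)c1c(C)cc(OC(=O)c2c(C)cc(OC)c(Cl)c2OB(Cl)Cl)cc1OB(Cl)Cl | intermediate
17 | methyl 4-[(3-chloro-2-hydroxy-4-methoxy-6-methylbenzoyl)oxy]-2-hydroxy-6-methylbenzoate | COC(=O)c1c(C)cc(OC(=O)c2c(C)cc(OC)c(Cl)c2O)cc1O | target

**Step count and risks**

Total step count: 7. Longest linear sequence: 7 steps (1 to 17); 7 and 12 enter as purchased building blocks.

Steps most likely to fail:

Step 6. The cycloaddition may be outrun by thermal decay of the silyl ketene acetal (silyl migration, or protodesilylation by methanol released from adduct that aromatizes early). The acyloxy group makes the diene less electron-rich than its silyloxy analogues, and the β-methyl group slows the ynoate. The fallback sets out from acid 6 and comes back at 15, joining the two rings by esterification after ring A exists. Acid 6 and commercial methyl 2,4-dihydroxy-6-methylbenzoate F1 are treated with trifluoroacetic anhydride in toluene at rt. The mixed anhydride formed in the flask, 3-chloro-2,4-dimethoxy-6-methylbenzoic trifluoroacetic anhydride F2, should acylate the 4-hydroxyl of F1, the 2-hydroxyl being tied up in its hydrogen bond to the ester. This gives 15, which continues with step 7.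

Step 5. The amide base may also remove a benzylic proton from the ring B methyl group (lateral lithiation of an ortho-toluate), the dienolate may shift its acyl group before it is silylated, and the ketene acetal may hydrolyse during isolation. The fallback sets out from acid 6 as its chloride 8 (first half of step 4) and comes back at the target 17; it forms the enolate before the aroyl group is attached. The known 4,4-dimethoxybut-3-en-2-one F3 is deprotonated at its acetyl methyl with LiN(i-Pr)2 in THF at −78 °C to lithium 4,4-dimethoxybuta-1,3-dien-2-olate F4. F4 is O-acylated by 8 in THF/DMPU to 4,4-dimethoxybuta-1,3-dien-2-yl 3-chloro-2,4-dimethoxy-6-methylbenzoate F5. Heating F5 with 12 should give the cycloadduct methyl 4-[(3-chloro-2,4-dimethoxy-6-methylbenzoyl)oxy]-6,6-dimethoxy-2-methylcyclohexa-1,4-diene-1-carboxylate F6, which loses methanol to methyl 4-[(3-chloro-2,4-dimethoxy-6-methylbenzoyl)oxy]-2-methoxy-6-methylbenzoate F7. BCl3 then cleaves both carbonyl-flanked methyl ethers, one on each ring, through the same chelate 16 to give 17.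

Step 4. Acylation may occur at carbon instead of oxygen, or acyl transfer from the shielded acid chloride may be slow enough for O-to-C acyl migration to intervene. The fallback sets out from 6 and 7 and comes back at 9, using a reaction that delivers the acyl group to the oxygen that carried silicon. Acid 6 with cyanuric fluoride and pyridine gives 3-chloro-2,4-dimethoxy-6-methylbenzoyl fluoride F8. Ester 7 with Me3SiCl and Et3N gives methyl 3-[(trimethylsilyl)oxy]but-2-enoate F9 (E/Z mixture; either isomer serves). Catalytic Bu4NF in THF then joins F8 and F9 by fluoride-catalysed O-acylation of the silyl enol ether, releasing fluorotrimethylsilane and giving 9.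

**Further compounds**

F1 | step 6 | methyl 2,4-dihydroxy-6-methylbenzoate | COC(=O)c1c(C)cc(O)cc1O
F2 | step 6 | 3-chloro-2,4-dimethoxy-6-methylbenzoic trifluoroacetic anhydride | O=C(OC(=O)C(F)(F)F)c1c(C)cc(OC)c(Cl)c1OC
F3 | step 5 | 4,4-dimethoxybut-3-en-2-one | CC(=O)C=C(OC)OC
F4 | step 5 | lithium 4,4-dimethoxybuta-1,3-dien-2-olate | [Li]OC(=C)C=C(OC)OC
F5 | step 5 | 4,4-dimethoxybuta-1,3-dien-2-yl 3-chloro-2,4-dimethoxy-6-methylbenzoate | C=C(OC(=O)c1c(C)cc(OC)c(Cl)c1OC)C=C(OC)OC
F6 | step 5 | methyl 4-[(3-chloro-2,4-dimethoxy-6-methylbenzoyl)oxy]-6,6-dimethoxy-2-methylcyclohexa-1,4-diene-1-carboxylate | COC(=O)C1=C(C)CC(OC(=O)c2c(C)cc(OC)c(Cl)c2OC)=CC1(OC)OC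
F7 | step 5 | methyl 4-[(3-chloro-2,4-dimethoxy-6-methylbenzoyl)oxy]-2-methoxy-6-methylbenzoate | COC(=O)c1c(C)cc(OC(=O)c2c(C)cc(OC)c(Cl)c2OC)cc1OC
F8 | step 4 | 3-chloro-2,4-dimethoxy-6-methylbenzoyl fluoride | O=C(F)c1c(C)cc(OC)c(Cl)c1OC
F9 | step 4 | methyl 3-[(trimethylsilyl)oxy]but-2-enoate | COC(=O)C=C(C)O[Si](C)(C)C
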